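**Retrosynthetic overview**

1. Numbering (briarane): C1 = quaternary ring-fusion carbon (CH3 = C15); C2–C9 = rest of the ten-membered ring (C2 OAc, C3=C4, C5=C16H2, C6 Cl, C7 O, C8 OH, C9 OAc); C10 = ring-fusion CH; ring A = C1, C10, C11 (CH3 = C20), C12, C13=C14; lactone = O–C7–C8–C17(C18)–C19.
2. Target ⇒ acetonide removal; γ-lactone by SmI2 Reformatsky closure (C8–C17) on a 7-O-(2-bromopropanoyl) 8-ketone; C6–Cl/C7–OH by HCl opening of a trans-6,7-epoxy-8-ketone made from a macrocyclic C6=C7 enone.
3. Ten-membered ring ⇒ intramolecular Horner–Wadsworth–Emmons olefination (C6=C7) between a C7/C8 β-ketophosphonate (ethynylphosphonate added to the C9 aldehyde) and a C6 enal (acyl Sonogashira/CBS/Lindlar sequence on the C2 acid).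
4. Ring A ⇒ key step: Wittig olefination (C12=C13) of a C9–C12 allylic ylide with the C13–C14–C1(C15)–C2 pseudo-acid 5-hydroxy-3-methylbutenolide, then thermal 6π-electrocyclization (C1–C10). Enabling feature: ring A is a cyclohex-13-ene whose cis-11,12-diol is the osmylation product of a cyclohexa-11,13-diene, i.e. the disrotatory closure product of a C10=C11–C12=C13–C14=C1 triene whose termini become C10 and the quaternary C1 and carry the trans-disposed C9 (outside) and C2 (inside, a carboxylate without α-hydrogen).
5. Order of ring formation: ring A (step 7, resolved in step 8) → ten-membered ring (step 20) → γ-lactone (step 24).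

Key step: step 7

Remark (assumption): α/β refer to ring A, β being the face of the C15 methyl group. The key step gives a racemate that is resolved classically in step 8. The ProPhenol (step 17) and BINOL (step 21) enantiomers named are those expected to serve, and the antipode would be taken if the empirical sense proved opposite.

**Route**

Step 1
Reactants: 1 3-methylfuran-2-carboxylic acid
Product: 2 5-hydroxy-3-methylfuran-2(5H)-one
Conditions: O2, rose bengal (cat.), visible light, MeOH/CH2Cl2, −10 °C
Reagents that add atoms: dioxygen, O=O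
Why: Singlet-oxygen [4+2] photo-oxygenation of the 2-furoic acid and decarboxylative collapse of the endoperoxide turns the carboxyl-bearing ring carbon into the lactone carbonyl, which places the methyl group at C3 of the hydroxybutenolide; no target stereocenter is set.

Step 2
Reactants: 3 (E)-4-chloro-3-methylbut-2-en-1-yl acetate
Product: 4 (E)-4-chloro-3-methylbut-2-en-1-ol
Conditions: AcCl (cat.), MeOH, 0 °C → rt
Reagents that add atoms: none
Why: Acid-catalysed transesterification frees the primary alcohol without displacing the allylic chloride or moving the (E)-alkene.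

Step 3
Reactants: 4 (E)-4-chloro-3-methylbut-2-en-1-ol
Product: 5 (E)-tert-butyl[(4-chloro-3-methylbut-2-en-1-yl)oxy]dimethylsilane
Conditions: TBSCl, imidazole, CH2Cl2, 0 °C
Reagents that add atoms: tert-butyldimethylsilyl chloride, CC(C)(C)[Si](C)(C)Cl
Why: Standard silylation of a primary alcohol gives an ether that survives ylide formation and is later removed selectively.

Step 4
Reactants: 5 (E)-tert-butyl[(4-chloro-3-methylbut-2-en-1-yl)oxy]dimethylsilane
Product: 6 (E)-{4-[(tert-butyldimethylsilyl)oxy]-2-methylbut-2-en-1-yl}triphenylphosphonium chloride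
Conditions: PPh3, MeCN, 60 °C
Reagents that add atoms: triphenylphosphine, c1ccc(cc1)P(c1ccccc1)c1ccccc1
Why: SN2 quaternisation of the primary allylic chloride gives the phosphonium salt with the (E)-alkene unchanged.

Step 5
Reactants: 7 2-bromo-3,3-diethoxyprop-1-ene; 8 ethynyltrimethylsilane
Product: 9 [3-(diethoxymethyl)but-3-en-1-yn-1-yl]trimethylsilane
Conditions: PdCl2(PPh3)2 (cat.), CuI (cat.), Et3N, THF, 40 °C
Reagents that add atoms: none
Why: Sonogashira coupling of the vinyl bromide joins C4 to C5 and leaves the acetal (masked C6 aldehyde) untouched.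

Step 6
Reactants: 9 [3-(diethoxymethyl)but-3-en-1-yn-1-yl]trimethylsilane
Product: 10 3-(diethoxymethyl)but-3-en-1-yne
Conditions: K2CO3 (cat.), MeOH, 0 °C
Reagents that add atoms: none
Why: Base-catalysed methanolysis cleaves the alkynyl C–Si bond selectively and gives the terminal alkyne.

Step 7
Reactants: 6 (E)-{4-[(tert-butyldimethylsilyl)oxy]-2-methylbut-2-en-1-yl}triphenylphosphonium chloride; 2 5-hydroxy-3-methylfuran-2(5H)-one
Product: 13 rac-(1S,6S)-6-(silyloxymethyl)-1,5-dimethylcyclohexa-2,4-diene-1-carboxylic acid, via phosphonium ylide 11 (not isolated), via sodium trienoate 12 (not isolated)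
Conditions: 2 + NaN(SiMe3)2 (1.0 equiv), THF, −78 °C, added to 11 [6 + NaN(SiMe3)2 (1.05 equiv), THF, −78 °C]; −78 → 0 °C; PhMe added, 100 °C (sealed); 1 M HCl work-up
Reagents that add atoms: none
Why: The semi-stabilised allylic ylide 11 adds to the open (Z)-formyl carboxylate form of pseudo-acid 2 (Wittig olefination, the reaction type used to make 13-cis-retinoic acid from a polyenyl ylide and a 5-hydroxybutenolide, which is known to favour the cis olefin at the new bond), forming the C12=C13 bond and giving the (2Z,4Z,6E)-trienoate 12. On heating, 12 undergoes a thermal disrotatory 6π-electrocyclization (closest precedent: ring closure of dehydrocitral-type (Z)-trienes to safranate-type cyclohexadienes), which forms the C1–C10 σ-bond and closes ring A as a six-membered ring in an all-carbon pericyclic mode. The two new stereocenters, quaternary C1 and C10, are formed together: disrotation places the two outside groups (C15 methyl and CH2OTBS) cis and the two inside groups (carboxylate and H) cis, so the (6E)-geometry carried by the ylide and the (2Z)-geometry locked in the butenolide ring of 2 translate into the trans relation of the C2 and C9 branches; the absolute sense is not controlled and the racemate is resolved in step 8. The selectivity needed is the (4Z)-geometry of the new alkene, since only that isomer can cyclise and the (4E)-isomer stays behind as a separable triene acid; it is secured by kinetic Wittig control with a non-conjugated ylide and a carboxylate-bearing aldehyde. Competing sigmatropic chemistry is designed out: the only inside substituent other than hydrogen is a carboxylate with no α-hydrogen, so the 1,7-hydrogen shift that usually outruns electrocyclization of cis-substituted trienes cannot occur, and the C9 branch that does carry hydrogens is outside.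

Step 8
Reactants: 13 rac-(1S,6S)-6-(silyloxymethyl)-1,5-dimethylcyclohexa-2,4-diene-1-carboxylic acid; 14 1-phenylethylamine of the enantiomeric series that crystallises with the (1S,6S)-acid
Product: 15 1-phenylethylammonium (1S,6S)-6-(silyloxymethyl)-1,5-dimethylcyclohexa-2,4-diene-1-carboxylate
Conditions: 14 (1.0 equiv), EtOAc/heptane, crystallisation and recrystallisation
Reagents that add atoms: none
Why: Classical resolution through diastereomeric ammonium carboxylates should deposit the salt of one enantiomer, which fixes the absolute configuration of C1 and C10 for the rest of the route.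

Step 9
Reactants: 15 1-phenylethylammonium (1S,6S)-carboxylate
Product: 16 (1S,4R,5S,6S)-6-(silyloxymethyl)-4,5-dihydroxy-1,5-dimethylcyclohex-2-ene-1-carboxylic acid
Conditions: K2OsO4·2H2O (cat.), N-methylmorpholine N-oxide, acetone/H2O, 0 °C → rt; aq. Na2SO3; partition at pH 3 (HCl)
Reagents that add atoms: N-methylmorpholine N-oxide, C[N+]1([O-])CCOCC1; water, O
Why: Catalytic osmylation attacks the more electron-rich trisubstituted C11=C12 bond of the diene from the α face, anti to the β-oriented C15 methyl and C9 silyloxymethyl groups, so the cis-11α,12α-diol (both new stereocenters) is set by substrate control while the hindered C13=C14 bond survives and the carboxylate form suppresses lactonisation.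

Step 10
Reactants: 16 diol acid
Product: 17 11,12-O-isopropylidene acid
Conditions: 2-methoxypropene, PPTS (cat.), CH2Cl2, 0 °C
Reagents that add atoms: 2-methoxypropene, COC(C)=C
Why: Acid-catalysed ketalisation of the cis-1,2-diol gives the dioxolane that masks the tertiary C11 and secondary C12 hydroxyls through all later acylations and oxidations.

Step 11
Reactants: 17 11,12-O-isopropylidene acid; 10 3-(diethoxymethyl)but-3-en-1-yne
Product: 19 C2 ynone, via acid chloride 18 (not isolated)
Conditions: 1-chloro-N,N,2-trimethylprop-1-en-1-amine, CH2Cl2, 0 °C; then 10, PdCl2(PPh3)2 (cat.), CuI (cat.), Et3N, THF, rt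
Reagents that add atoms: none
Why: Neutral conversion of the hindered acid into its chloride and palladium/copper-catalysed acyl Sonogashira coupling form the C2–C3 bond without touching silyl ether, acetal or acetonide, and the quaternary α-carbon excludes ketene formation or epimerisation.

Step 12
Reactants: 19 C2 ynone
Product: 20 C2 propargylic alcohol
Conditions: (S)-2-methyl-CBS-oxazaborolidine (cat.), catecholborane, PhMe, −78 °C
Reagents that add atoms: none
Why: Corey–Bakshi–Shibata reduction distinguishes the quaternary C1 substituent (large) from the linear alkynyl group (small), so hydride is delivered to one face and the C2 carbinol stereocenter is set by catalyst control.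

Step 13
Reactants: 20 C2 propargylic alcohol
Product: 21 (3Z)-allylic alcohol
Conditions: H2 (1 atm), Pd/CaCO3 poisoned with Pb(OAc)2 (Lindlar), quinoline, EtOAc, rt
Reagents that add atoms: none
Why: Lindlar semi-hydrogenation adds hydrogen syn to the alkyne only, which fixes the (3Z)-alkene of the C3=C4–C5=C16 diene and leaves the 1,1-disubstituted and ring alkenes alone.

Step 14
Reactants: 21 (3Z)-allylic alcohol
Product: 22 C2 acetate
Conditions: Ac2O, DMAP (cat.), pyridine, 0 °C → rt
Reagents that add atoms: acetic anhydride, CC(=O)OC(C)=O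
Why: DMAP-catalysed acetylation installs the C2 acetate of the target, which also protects the allylic alcohol during the oxidation in step 16.

Step 15
Reactants: 22 C2 acetate
Product: 23 C9 primary alcohol
Conditions: HF·pyridine, pyridine, THF, 0 °C
Reagents that add atoms: none
Why: Buffered fluoride cleaves the primary silyl ether without hydrolysing the acetal, the acetonide or the acetate.

Step 16
Reactants: 23 C9 primary alcohol
Product: 24 C9 aldehyde
Conditions: Dess–Martin periodinane, NaHCO3, CH2Cl2, 0 °C → rt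
Reagents that add atoms: none
Why: Dess–Martin oxidation gives the aldehyde under neutral buffered conditions, and the C10 stereocenter, flanked by two fully substituted carbons, should not epimerise.

Step 17
Reactants: 24 C9 aldehyde; 25 diethyl ethynylphosphonate
Product: 26 (9R)-propargylic alcohol
Conditions: Me2Zn (3 equiv), (S,S)-ProPhenol (cat.), PhMe, 0 °C → rt; aq. NH4Cl
Reagents that add atoms: none
Why: Dinuclear zinc–ProPhenol catalysed alkynylation forms the C8–C9 bond, the chiral ligand directing the alkynylzinc to the Si face of the aldehyde so that the C9 carbinol stereocenter is set by reagent control under conditions that tolerate the acetate.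

Step 18
Reactants: 26 (9R)-propargylic alcohol
Product: 27 2,9-diacetate
Conditions: Ac2O, DMAP (cat.), pyridine, 0 °C
Reagents that add atoms: acetic anhydride, CC(=O)OC(C)=O
Why: Acetylation installs the C9 acetate of the target and provides the propargylic ester that assists the regioselective hydration of step 19.

Step 19
Reactants: 27 2,9-diacetate
Product: 29 enal β-ketophosphonate, via acetal β-ketophosphonate 28 (not isolated)
Conditions: Ph3PAuCl (cat.), AgOTf (cat.), 1,4-dioxane/H2O, rt; then 5% aq. oxalic acid, rt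
Reagents that add atoms: water, O
Why: Cationic gold-catalysed hydration of the alkynylphosphonate, directed both by phosphoryl polarisation and by anchimeric assistance of the propargylic acetate, places the ketone at C8, and mild acid then hydrolyses the allylic acetal to the C6 aldehyde while the ketal of the cis-diol survives.

Step 20
Reactants: 29 enal β-ketophosphonate
Product: 30 bicyclic (3Z,6E)-trienone
Conditions: LiCl, iPr2NEt, MeCN, high dilution (1 mM, slow addition), rt
Reagents that add atoms: none
Why: Intramolecular Horner–Wadsworth–Emmons olefination under high dilution with LiCl/amine activation closes the ten-membered ring by forming the conjugated (E)-C6=C7 enone, and the weak base leaves the C9 α-acetoxy stereocenter intact.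

Step 21
Reactants: 30 bicyclic (3Z,6E)-trienone
Product: 31 (6R,7S)-trans-6,7-epoxy ketone
Conditions: La(O-iPr)3 (cat.), (R)-BINOL (cat.), Ph3As=O (cat.), tert-butyl hydroperoxide, 4 Å molecular sieves, THF, rt
Reagents that add atoms: tert-butyl hydroperoxide, CC(C)(C)OO
Why: Lanthanum–BINOL-catalysed nucleophilic (Weitz–Scheffer-type) epoxidation is chemoselective for the electron-poor C6=C7 bond over the other four alkenes, gives the trans epoxide from the (E)-enone, and sets C6 and C7 under control of the chiral ligand.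

Step 22
Reactants: 31 (6R,7S)-trans-6,7-epoxy ketone
Product: 32 (6S,7R)-6-chloro-7-hydroxy 8-ketone
Conditions: HCl (1 M in Et2O, 1.1 equiv), CH2Cl2, −78 → −40 °C
Reagents that add atoms: hydrogen chloride, Cl
Why: Acid-promoted epoxide opening by chloride should occur with inversion at C6, the allylic carbon that best supports positive charge (C7 is deactivated by the adjacent carbonyl), converting the trans epoxide into the anti chlorohydrin with the C6 and C7 configurations of the target.

Step 23
Reactants: 32 (6S,7R)-6-chloro-7-hydroxy 8-ketone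
Product: 33 7-O-(2-bromopropanoyl) ester
Conditions: 2-bromopropanoyl bromide, pyridine, CH2Cl2, −40 °C
Reagents that add atoms: 2-bromopropanoyl bromide, CC(Br)C(Br)=O
Why: O-Acylation of the only free hydroxyl (C7) with an acid bromide and a weak base at low temperature avoids elimination of the β-chloride and acyl migration, and the configuration at the CHBr carbon is irrelevant because it becomes an enolate.

Step 24
Reactants: 33 7-O-(2-bromopropanoyl) ester
Product: 34 11,12-O-isopropylidene derivative of the target
Conditions: SmI2 (2.2 equiv), THF, −78 °C; AcOH quench at −78 °C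
Reagents that add atoms: none
Why: SmI2 reduces the α-bromo ester much faster than the ketone or the allylic chloride, and the samarium enolate adds intramolecularly to the C8 ketone (Reformatsky-type aldol closing the five-membered lactone) through a chelated bicyclic transition state that puts the bulky C9 branch trans to C6 and the C17 methyl cis to the new 8-hydroxyl, which sets C8 and C17.

Step 25
Reactants: 34 11,12-O-isopropylidene derivative of the target
Product: 35 CNP0317097.1
Conditions: AcOH/H2O (4:1), 40 °C
Reagents that add atoms: none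
Why: Mild aqueous acid hydrolyses the isopropylidene ketal to the free cis-11,12-diol without cleaving the acetates, the lactone or the allylic chloride.

**Compound list**

1 | 3-methylfuran-2-carboxylic acid | Cc1ccoc1C(=O)O | starting material
2 | 5-hydroxy-3-methylfuran-2(5H)-one (racemic lactol; pseudo-acid of (Z)-2-methyl-4-oxobut-2-enoic acid) | CC1=CC(O)OC1=O | intermediate
3 | (E)-4-chloro-3-methylbut-2-en-1-yl acetate | CC(=O)OC/C=C(\C)CCl | starting material
4 | (E)-4-chloro-3-methylbut-2-en-1-ol | OC/C=C(\C)CCl | intermediate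
5 | (E)-tert-butyl[(4-chloro-3-methylbut-2-en-1-yl)oxy]dimethylsilane | CC(C)(C)[Si](C)(C)OC/C=C(\C)CCl | intermediate
6 | (E)-{4-[(tert-butyldimethylsilyl)oxy]-2-methylbut-2-en-1-yl}triphenylphosphonium chloride | CC(C)(C)[Si](C)(C)OC/C=C(\C)C[P+](c1ccccc1)(c1ccccc1)c1ccccc1.[Cl-] | intermediate
7 | 2-bromo-3,3-diethoxyprop-1-ene (2-bromoacrolein diethyl acetal) | CCOC(OCC)C(Br)=C | starting material
8 | ethynyltrimethylsilane | C#C[Si](C)(C)C | starting material
9 | [3-(diethoxymethyl)but-3-en-1-yn-1-yl]trimethylsilane | CCOC(OCC)C(=C)C#C[Si](C)(C)C | intermediate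
10 | 3-(diethoxymethyl)but-3-en-1-yne | CCOC(OCC)C(=C)C#C | intermediate
11 | (E)-{4-[(tert-butyldimethylsilyl)oxy]-2-methylbut-2-en-1-ylidene}triphenylphosphorane | CC(C)(C)[Si](C)(C)OC/C=C(\C)C=P(c1ccccc1)(c1ccccc1)c1ccccc1 | intermediate
12 | sodium (2Z,4Z,6E)-8-[(tert-butyldimethylsilyl)oxy]-2,6-dimethylocta-2,4,6-trienoate | CC(C)(C)[Si](C)(C)OC/C=C(\C)/C=C\C=C(\C)C(=O)[O-].[Na+] | intermediate
13 | rac-(1S,6S)-6-{[(tert-butyldimethylsilyl)oxy]methyl}-1,5-dimethylcyclohexa-2,4-diene-1-carboxylic acid (racemate; SMILES shows the relative configuration, CO2H and CH2OTBS trans) | OC(=O)[C@@]1(C)C=CC=C(C)[C@@H]1CO[Si](C)(C)C(C)(C)C | intermediate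
14 | 1-phenylethylamine (one enantiomer; configuration of the amine not encoded in the SMILES of 14 and 15) | CC(N)c1ccccc1 | starting material
15 | 1-phenylethylammonium (1S,6S)-6-{[(tert-butyldimethylsilyl)oxy]methyl}-1,5-dimethylcyclohexa-2,4-diene-1-carboxylate | CC([NH3+])c1ccccc1.[O-]C(=O)[C@@]1(C)C=CC=C(C)[C@@H]1CO[Si](C)(C)C(C)(C)C | intermediate
16 | (1S,4R,5S,6S)-6-{[(tert-butyldimethylsilyl)oxy]methyl}-4,5-dihydroxy-1,5-dimethylcyclohex-2-ene-1-carboxylic acid (11α,12α-diol; C15 methyl and CH2OTBS β, CO2H α) | OC(=O)[C@@]1(C)C=C[C@@H](O)[C@@](C)(O)[C@@H]1CO[Si](C)(C)C(C)(C)C | intermediate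
17 | 11,12-O-isopropylidene derivative of 16 (cis-fused 2,2-dimethyl-1,3-dioxolane on the α face) | OC(=O)[C@@]1(C)C=C[C@H]2OC(C)(C)O[C@@]2(C)[C@@H]1CO[Si](C)(C)C(C)(C)C | intermediate
18 | acid chloride of 17 | ClC(=O)[C@@]1(C)C=C[C@H]2OC(C)(C)O[C@@]2(C)[C@@H]1CO[Si](C)(C)C(C)(C)C | intermediate
19 | C2 ynone: 17 with CO2H replaced by C(=O)–C≡C–C(=CH2)–CH(OEt)2 | CCOC(OCC)C(=C)C#CC(=O)[C@@]1(C)C=C[C@H]2OC(C)(C)O[C@@]2(C)[C@@H]1CO[Si](C)(C)C(C)(C)C | intermediate
20 | C2 propargylic alcohol from 19, C2–O configured as in the target | CCOC(OCC)C(=C)C#C[C@@H](O)[C@@]1(C)C=C[C@H]2OC(C)(C)O[C@@]2(C)[C@@H]1CO[Si](C)(C)C(C)(C)C | intermediate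
21 | (3Z)-allylic alcohol: side chain CH(OH)–CH=CH–C(=CH2)–CH(OEt)2 on C1 | CCOC(OCC)C(=C)/C=C\[C@@H](O)[C@@]1(C)C=C[C@H]2OC(C)(C)O[C@@]2(C)[C@@H]1CO[Si](C)(C)C(C)(C)C | intermediate
22 | C2 acetate of 21 | CCOC(OCC)C(=C)/C=C\[C@@H](OC(C)=O)[C@@]1(C)C=C[C@H]2OC(C)(C)O[C@@]2(C)[C@@H]1CO[Si](C)(C)C(C)(C)C | intermediate
23 | C9 primary alcohol (22 without the silyl group) | CCOC(OCC)C(=C)/C=C\[C@@H](OC(C)=O)[C@@]1(C)C=C[C@H]2OC(C)(C)O[C@@]2(C)[C@@H]1CO | intermediate
24 | C9 aldehyde (CHO on C10) | CCOC(OCC)C(=C)/C=C\[C@@H](OC(C)=O)[C@@]1(C)C=C[C@H]2OC(C)(C)O[C@@]2(C)[C@@H]1C=O | intermediate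
25 | diethyl ethynylphosphonate | C#CP(=O)(OCC)OCC | starting material
26 | (9R)-propargylic alcohol: C10–CH(OH)–C≡C–P(O)(OEt)2 | CCOC(OCC)C(=C)/C=C\[C@@H](OC(C)=O)[C@@]1(C)C=C[C@H]2OC(C)(C)O[C@@]2(C)[C@@H]1[C@@H](O)C#CP(=O)(OCC)OCC | intermediate
27 | 2,9-diacetate of 26 | CCOC(OCC)C(=C)/C=C\[C@@H](OC(C)=O)[C@@]1(C)C=C[C@H]2OC(C)(C)O[C@@]2(C)[C@@H]1[C@@H](OC(C)=O)C#CP(=O)(OCC)OCC | intermediate
28 | β-ketophosphonate C10–CH(OAc)–C(=O)–CH2–P(O)(OEt)2 with the C6 diethyl acetal intact | CCOC(OCC)C(=C)/C=C\[C@@H](OC(C)=O)[C@@]1(C)C=C[C@H]2OC(C)(C)O[C@@]2(C)[C@@H]1[C@@H](OC(C)=O)C(=O)CP(=O)(OCC)OCC | intermediate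
29 | enal β-ketophosphonate (28 with the acetal hydrolysed to the C6 aldehyde) | O=CC(=C)/C=C\[C@@H](OC(C)=O)[C@@]1(C)C=C[C@H]2OC(C)(C)O[C@@]2(C)[C@@H]1[C@@H](OC(C)=O)C(=O)CP(=O)(OCC)OCC | intermediate
30 | bicyclic trienone: ten-membered ring C1–C10 fused to ring A; 2-OAc, (3Z)-ene, 5-methylene, (6E)-en-8-one, 9-OAc, 11α,12α-acetonide | C=C1/C=C\[C@@H](OC(C)=O)[C@@]2(C)C=C[C@H]3OC(C)(C)O[C@@]3(C)[C@@H]2[C@@H](OC(C)=O)C(=O)/C=C/1 | intermediate
31 | (6R,7S)-trans-6,7-epoxide of 30 | C=C1/C=C\[C@@H](OC(C)=O)[C@@]2(C)C=C[C@H]3OC(C)(C)O[C@@]3(C)[C@@H]2[C@@H](OC(C)=O)C(=O)[C@H]4O[C@@H]41 | intermediate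
32 | (6S,7R)-6-chloro-7-hydroxy 8-ketone | C=C1/C=C\[C@@H](OC(C)=O)[C@@]2(C)C=C[C@H]3OC(C)(C)O[C@@]3(C)[C@@H]2[C@@H](OC(C)=O)C(=O)[C@@H](O)[C@H]1Cl | intermediate
33 | 7-O-(2-bromopropanoyl) ester of 32 (both epimers at the CHBr carbon) | C=C1/C=C\[C@@H](OC(C)=O)[C@@]2(C)C=C[C@H]3OC(C)(C)O[C@@]3(C)[C@@H]2[C@@H](OC(C)=O)C(=O)[C@@H](OC(=O)C(C)Br)[C@H]1Cl | intermediate
34 | 11,12-O-isopropylidene derivative of the target | C=C1/C=C\[C@@H](OC(C)=O)[C@@]2(C)C=C[C@H]3OC(C)(C)O[C@@]3(C)[C@@H]2[C@@H](OC(C)=O)[C@]2(O)[C@@H](C)C(=O)O[C@H]2[C@H]1Cl | intermediate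
35 | CNP0317097.1 | C=C1/C=C\[C@@H](OC(C)=O)[C@@]2(C)C=C[C@@H](O)[C@@](C)(O)[C@@H]2[C@@H](OC(C)=O)[C@]2(O)[C@@H](C)C(=O)O[C@H]2[C@H]1Cl | target

**Step count and risks**

Total step count: 25. Longest linear sequence: 22 steps (from 3 through steps 2–4 and 7–25).

Steps most likely to fail:

Step 7. Material may be lost through formation of the non-cyclising (4E)-olefin in the Wittig event, through base-induced isomerisation of the (2Z)-enoate before olefination, and through slow ring closure at the hindered terminus that becomes the quaternary C1. Fallback, setting out from 2 and returning at 13: the sodium salt of 2 is olefinated with iodomethylenetriphenylphosphorane (Stork–Zhao) to (2Z,4Z)-5-iodo-2-methylpenta-2,4-dienoic acid F1, so the cis alkene comes from a Z-selective iodo-olefination instead of from the allylic ylide. Stille coupling (Pd2(dba)3, AsPh3, CuI) with the known (E)-tert-butyldimethyl{[3-(tributylstannyl)but-2-en-1-yl]oxy}silane F2 then builds the C11–C12 bond with retention of both geometries and gives (2Z,4Z,6E)-8-[(tert-butyldimethylsilyl)oxy]-2,6-dimethylocta-2,4,6-trienoic acid F3, which is heated in toluene to close ring A and give 13.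

Step 20. Oligomerisation and Diels–Alder dimerisation of the 2-alkenylacrolein may compete with a strained ten-membered ring closure, and the base may epimerise C9. Fallback, setting out from 24 and returning at 30: aldehyde 24 is alkynylated with ethynyltrimethylsilane 8 (Me2Zn, ProPhenol) to the trimethylsilyl propargylic alcohol F4 and acetylated to the propargylic acetate F5. N-Bromosuccinimide with AgNO3 (cat.) converts the silylalkyne into the bromoalkyne F6, and gold-catalysed hydration with acetal hydrolysis gives the α-bromomethyl ketone enal F7. SmI2 at high dilution (−78 °C) then forms the samarium enolate, which closes the ten-membered ring by an intramolecular Reformatsky-type aldol addition to the macrocyclic β-hydroxy ketone F8, and dehydration with Burgess reagent gives enone 30.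

Step 22. Chloride may attack the wrong position (C7 by direct displacement α to the ketone, or C16 in an SN2′ sense), and the C6 configuration may erode through an allylic cation. Fallback, setting out from 31 and returning at 34: the zinc Reformatsky reagent from ethyl 2-bromopropanoate is added to the C8 ketone of 31 to give the epoxy β-hydroxy ester F9. With the carbonyl gone, chloride delivered from ClTi(O-iPr)3 opens the 2,3-epoxy alcohol at the distal allylic C6 with inversion to the chlorohydrin ester F10, which lactonises (PPTS, toluene, 60 °C) to 34, so steps 22–24 are bypassed.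

**Further compounds**

F1 | step 7 | (2Z,4Z)-5-iodo-2-methylpenta-2,4-dienoic acid | OC(=O)/C(C)=C\C=C/I
F2 | step 7 | (E)-tert-butyldimethyl{[3-(tributylstannyl)but-2-en-1-yl]oxy}silane | CCCC[Sn](CCCC)(CCCC)/C(C)=C/CO[Si](C)(C)C(C)(C)C
F3 | step 7 | (2Z,4Z,6E)-8-[(tert-butyldimethylsilyl)oxy]-2,6-dimethylocta-2,4,6-trienoic acid | CC(C)(C)[Si](C)(C)OC/C=C(\C)/C=C\C=C(\C)C(=O)O
F4 | step 20 | trimethylsilyl propargylic alcohol: C10–CH(OH)–C≡C–SiMe3 analogue of 26 | CCOC(OCC)C(=C)/C=C\[C@@H](OC(C)=O)[C@@]1(C)C=C[C@H]2OC(C)(C)O[C@@]2(C)[C@@H]1[C@@H](O)C#C[Si](C)(C)C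
F5 | step 20 | propargylic acetate of F4 | CCOC(OCC)C(=C)/C=C\[C@@H](OC(C)=O)[C@@]1(C)C=C[C@H]2OC(C)(C)O[C@@]2(C)[C@@H]1[C@@H](OC(C)=O)C#C[Si](C)(C)C
F6 | step 20 | bromoalkyne: C10–CH(OAc)–C≡C–Br | CCOC(OCC)C(=C)/C=C\[C@@H](OC(C)=O)[C@@]1(C)C=C[C@H]2OC(C)(C)O[C@@]2(C)[C@@H]1[C@@H](OC(C)=O)C#CBr
F7 | step 20 | α-bromomethyl ketone enal: C10–CH(OAc)–C(=O)–CH2Br with the C6 aldehyde | O=CC(=C)/C=C\[C@@H](OC(C)=O)[C@@]1(C)C=C[C@H]2OC(C)(C)O[C@@]2(C)[C@@H]1[C@@H](OC(C)=O)C(=O)CBr
F8 | step 20 | macrocyclic β-hydroxy ketone (6-hydroxy-8-ketone, both C6 epimers) | C=C1/C=C\[C@@H](OC(C)=O)[C@@]2(C)C=C[C@H]3OC(C)(C)O[C@@]3(C)[C@@H]2[C@@H](OC(C)=O)C(=O)CC1O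
F9 | step 22 | epoxy β-hydroxy ester: 6,7-epoxide with C8(OH)–CH(CH3)–CO2Et | C=C1/C=C\[C@@H](OC(C)=O)[C@@]2(C)C=C[C@H]3OC(C)(C)O[C@@]3(C)[C@@H]2[C@@H](OC(C)=O)[C@](O)([C@@H](C)C(=O)OCC)[C@H]4O[C@@H]41
F10 | step 22 | chlorohydrin ester: 6-chloro-7,8-dihydroxy with C8–CH(CH3)–CO2Et | C=C1/C=C\[C@@H](OC(C)=O)[C@@]2(C)C=C[C@H]3OC(C)(C)O[C@@]3(C)[C@@H]2[C@@H](OC(C)=O)[C@](O)([C@@H](C)C(=O)OCC)[C@@H](O)[C@H]1Cl
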